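**Retrosynthetic overview**

- The target is a cis-fused 2,2a,7,7a-tetrahydro-1H-cyclobuta[a]indene (C1 = CMe2, C2 = CH-aryl, C2a/C7a = ring-fusion CH, C7 = CH2). The C6–OH is unmasked last from a MOM ether, and one methyl on C1 is carried through the ring construction as a formyl group.
- The key disconnection cuts C2a–C7a and C1–C2 in one amine-catalysed cascade from the acyclic stilbene enal 12. The cyclopentane closes first (5-exo) and the cyclobutane last (4-exo).
- Enabling feature: the 4-hydroxyl of the catechol ring (ring B) is para to C2. Through ring B it makes the stilbene carbon that becomes C2a a vinylogous phenol nucleophile and then turns C2 into a p-quinone methide electrophile. The C7a=C1 enal supplies the matching iminium acceptor (C7a) and enamine donor (C1).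
- The stilbene comes from a Heck coupling of ring A bromide 7 with styrene 10. Ring A is dressed from 3-bromo-5-methoxyphenol by Claisen rearrangement (allyl, later the enal arm by cross-metathesis), iodination and Negishi prenylation.
- Both benzene rings are bought; the only ring-forming step is step 11.

Key step: step 11

Assumption: the pseudo-enantiomer of the cinchona primary amine is chosen to expose the face of the iminium β-carbon that gives (7aS); the C1 epimer drawn for 13 is the expected one, and either epimer converges on 15.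

**Route**

Step 1
Reactants: 1 3-bromo-5-methoxyphenol
Product: 2 1-bromo-3-methoxy-5-(prop-2-en-1-yloxy)benzene
Conditions: allyl bromide, K2CO3, acetone, reflux
Reagents that add atoms: allyl bromide, C=CCBr
Why: Williamson ether synthesis of a phenoxide with a reactive primary allylic bromide; no stereocenter is formed.

Step 2
Reactants: 2 1-bromo-3-methoxy-5-(prop-2-en-1-yloxy)benzene
Product: 3 3-bromo-5-methoxy-2-(prop-2-en-1-yl)phenol
Conditions: PhNEt2, 190 °C
Reagents that add atoms: none
Why: Aromatic Claisen rearrangement ([3,3]-sigmatropic shift, then tautomerisation), which should favour the ortho position between oxygen and bromine because a meta acceptor directs towards itself and the meta methoxy group directs to its own para position; the minor regioisomer would be removed by chromatography and no stereocenter is formed.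

Step 3
Reactants: 3 3-bromo-5-methoxy-2-(prop-2-en-1-yl)phenol
Product: 4 1-bromo-5-methoxy-3-(methoxymethoxy)-2-(prop-2-en-1-yl)benzene
Conditions: MOMCl, i-Pr2NEt, CH2Cl2, 0 °C to rt
Reagents that add atoms: chloromethyl methyl ether, COCCl
Why: O-alkylation of the phenol with an α-chloro ether (MOM protection), needed so that this oxygen cannot add to the enal arm later; no stereocenter is formed.

Step 4
Reactants: 4 1-bromo-5-methoxy-3-(methoxymethoxy)-2-(prop-2-en-1-yl)benzene
Product: 5 1-bromo-6-iodo-5-methoxy-3-(methoxymethoxy)-2-(prop-2-en-1-yl)benzene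
Conditions: N-iodosuccinimide, CF3CO2H (10 mol %), MeCN, 0 °C
Reagents that add atoms: N-iodosuccinimide, O=C1CCC(=O)N1I
Why: Electrophilic aromatic iodination at the free position para to one alkoxy group and ortho to the other (the site at which 1-bromo-3,5-dialkoxybenzenes are known to be substituted, in preference to the position between the two oxygens), which should be much faster than attack on the monosubstituted alkene; no stereocenter is formed.

Step 5
Reactants: 5 1-bromo-6-iodo-5-methoxy-3-(methoxymethoxy)-2-(prop-2-en-1-yl)benzene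
Product: 6 1-bromo-5-methoxy-3-(methoxymethoxy)-6-(3-methylbut-2-en-1-yl)-2-(prop-2-en-1-yl)benzene
Conditions: 1-bromo-3-methylbut-2-ene, Zn, LiCl, THF, rt; then 5, Pd(OAc)2 (2 mol %), CPhos (4 mol %), THF, 0 °C to rt
Reagents that add atoms: (3-methylbut-2-en-1-yl)zinc bromide, CC(C)=CC[Zn]Br, made in the flask from 1-bromo-3-methylbut-2-ene, CC(C)=CCBr, and zinc, [Zn]
Why: Negishi cross-coupling in which oxidative addition should take place at C–I in preference to C–Br and the CPhos ligand is known to enforce coupling at the unsubstituted terminus of the prenyl-zinc reagent (linear prenyl product); no stereocenter is formed.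

Step 6
Reactants: 6 1-bromo-5-methoxy-3-(methoxymethoxy)-6-(3-methylbut-2-en-1-yl)-2-(prop-2-en-1-yl)benzene
Product: 7 (2E)-4-[2-bromo-4-methoxy-6-(methoxymethoxy)-3-(3-methylbut-2-en-1-yl)phenyl]-2-methylbut-2-enal
Conditions: methacrolein (8 equiv), second-generation Hoveyda–Grubbs catalyst (5 mol %), CH2Cl2, 40 °C
Reagents that add atoms: methacrolein, CC(=C)C=O
Why: Olefin cross-metathesis of the terminal allyl group with methacrolein, a reaction type that gives the (E)-trisubstituted enal, while the trisubstituted prenyl alkene should react far more slowly; no stereocenter is formed.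

Step 7
Reactants: 8 3,4-dihydroxybenzaldehyde
Product: 9 3,4-bis[(tert-butyldimethylsilyl)oxy]benzaldehyde
Conditions: TBSCl (2.3 equiv), imidazole, DMF, rt
Reagents that add atoms: tert-butyldimethylsilyl chloride, CC(C)(C)[Si](C)(C)Cl
Why: Imidazole-promoted silylation of both phenols, giving ethers that should survive the Wittig and Heck steps and are removed by fluoride.

Step 8
Reactants: 9 3,4-bis[(tert-butyldimethylsilyl)oxy]benzaldehyde
Product: 10 4-ethenyl-1,2-bis[(tert-butyldimethylsilyl)oxy]benzene
Conditions: Ph3PCH3Br, NaN(SiMe3)2, THF, 0 °C; then 9, 0 °C to rt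
Reagents that add atoms: methyltriphenylphosphonium bromide, C[P+](c1ccccc1)(c1ccccc1)c1ccccc1.[Br-]
Why: Wittig methylenation of the aldehyde with a non-stabilised ylide generated without excess base, so that the aryl silyl ethers stay in place; no stereocenter is formed.

Step 9
Reactants: 7 (2E)-4-[2-bromo-4-methoxy-6-(methoxymethoxy)-3-(3-methylbut-2-en-1-yl)phenyl]-2-methylbut-2-enal; 10 4-ethenyl-1,2-bis[(tert-butyldimethylsilyl)oxy]benzene
Product: 11 (2E)-4-[2-{(E)-2-[3,4-bis(tert-butyldimethylsilyloxy)phenyl]ethenyl}-4-methoxy-6-(methoxymethoxy)-3-(3-methylbut-2-en-1-yl)phenyl]-2-methylbut-2-enal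
Conditions: Pd2(dba)3 (2.5 mol %), [HP(t-Bu)3]BF4 (10 mol %), Cy2NMe, 1,4-dioxane, 80 °C
Reagents that add atoms: none
Why: Mizoroki–Heck reaction with a bulky electron-rich phosphine able to activate the doubly ortho-substituted aryl bromide, syn-insertion at the styrene terminus and syn-β-hydride elimination giving the (E)-stilbene, while the tertiary amine base cannot condense with the enal.

Step 10
Reactants: 11 (2E)-4-[2-{(E)-2-[3,4-bis(tert-butyldimethylsilyloxy)phenyl]ethenyl}-4-methoxy-6-(methoxymethoxy)-3-(3-methylbut-2-en-1-yl)phenyl]-2-methylbut-2-enal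
Product: 12 (2E)-4-[2-[(E)-2-(3,4-dihydroxyphenyl)ethenyl]-4-methoxy-6-(methoxymethoxy)-3-(3-methylbut-2-en-1-yl)phenyl]-2-methylbut-2-enal
Conditions: Bu4NF (2.2 equiv), AcOH (2.5 equiv), THF, 0 °C
Reagents that add atoms: none
Why: Fluoride cleavage of the two aryl silyl ethers, buffered with acetic acid so that no phenoxide is present to attack the enal in an uncatalysed background reaction; the MOM ether is unaffected.

Step 11
Reactants: 12 (2E)-4-[2-[(E)-2-(3,4-dihydroxyphenyl)ethenyl]-4-methoxy-6-(methoxymethoxy)-3-(3-methylbut-2-en-1-yl)phenyl]-2-methylbut-2-enal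
Product: 13 (1R,2R,2aR,7aS)-2-(3,4-dihydroxyphenyl)-4-methoxy-6-(methoxymethoxy)-1-methyl-3-(3-methylbut-2-en-1-yl)-2,2a,7,7a-tetrahydro-1H-cyclobuta[a]indene-1-carbaldehyde
Conditions: 9-amino-9-deoxy-epi-quinidine or 9-amino-9-deoxy-epi-quinine (20 mol %, pseudo-enantiomer chosen for the 7aS configuration), CF3CO2H (30 mol %), toluene/CHCl3 (4:1), 25 °C, N2; stopped at full conversion
Reagents that add atoms: none
Why: Proposed new method: the primary amine condenses with the α-methyl enal to an iminium ion, the stilbene carbon next to ring A adds to its β-carbon as a vinylogous phenol (donation from the para hydroxyl of ring B) to give a p-quinone methide and an enamine, and the enamine α-carbon then adds 1,6 to the quinone methide carbon before hydrolysis releases the catalyst; the closest known reaction types are the amine-catalysed iminium–enamine formal [2+2] cycloaddition of enals with 2-vinylpyrroles, the ammonium-salt-catalysed stepwise [2+2] cycloaddition of α-substituted acroleins with alkenes, primary-amine activation of α-branched enals, and the enamine 1,6-addition of aldehydes to p-quinone methides. The cyclopentane closes first by 5-exo-trig attack (C2a–C7a bond) and the cyclobutane last by 4-exo-trig attack (C1–C2 bond). C7a is set by the catalyst, which exposes one face of the iminium β-carbon; C2a follows because only the cis-1,2-disubstituted indane can close the four-membered ring, the trans adduct reverting by retro-Michael reaction; C2 is set in the ring closure with the aryl group on the convex face, trans to ring A; the configuration at C1 is of no consequence because that carbon becomes CMe2. The step needs chemoselectivity for the oxidised arm over the prenyl group, which only the aldehyde provides; the MOM ether blocks oxa-Michael addition of the neighbouring oxygen, and stopping at full conversion keeps the reversible donor–acceptor cyclobutane under kinetic control.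

Step 12
Reactants: 13 (1R,2R,2aR,7aS)-2-(3,4-dihydroxyphenyl)-4-methoxy-6-(methoxymethoxy)-1-methyl-3-(3-methylbut-2-en-1-yl)-2,2a,7,7a-tetrahydro-1H-cyclobuta[a]indene-1-carbaldehyde
Product: 15 4-[(2S,2aR,7aS)-4-methoxy-6-(methoxymethoxy)-1,1-dimethyl-3-(3-methylbut-2-en-1-yl)-2,2a,7,7a-tetrahydro-1H-cyclobuta[a]inden-2-yl]benzene-1,2-diol, via N-silyl hydrazone 14 (not isolated)
Conditions: 1,2-bis(tert-butyldimethylsilyl)hydrazine, Sc(OTf)3 (1 mol %), CH2Cl2, rt; volatiles removed; then KOtBu, t-BuOH, DMSO, rt, argon; then H2O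
Reagents that add atoms: 1,2-bis(tert-butyldimethylsilyl)hydrazine, CC(C)(C)[Si](C)(C)NN[Si](C)(C)C(C)(C)C (its atoms are kept only in 14; none remain in 15)
Why: Wolff–Kishner-type reduction through the N-silyl hydrazone, which forms under neutral conditions and should lose N2 at room temperature by an anionic, non-radical pathway that leaves the cyclobutane closed; the three ring stereocenters are not acidic and stay untouched, the stereocenter at C1 disappears, and any O-silylation of the catechol would be reversed by the tert-butoxide.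

Step 13
Reactants: 15 4-[(2S,2aR,7aS)-4-methoxy-6-(methoxymethoxy)-1,1-dimethyl-3-(3-methylbut-2-en-1-yl)-2,2a,7,7a-tetrahydro-1H-cyclobuta[a]inden-2-yl]benzene-1,2-diol
Product: 16 (2S,2aR,7aS)-2-(3,4-dihydroxyphenyl)-4-methoxy-1,1-dimethyl-3-(3-methylbut-2-en-1-yl)-2,2a,7,7a-tetrahydro-1H-cyclobuta[a]inden-6-ol
Conditions: HCl (cat.), MeOH, 40 °C
Reagents that add atoms: none
Why: Acid-catalysed acetal exchange (MOM cleavage) under mild conditions that should not hydrate the prenyl group, which has no neighbouring free phenol to cyclise with; the stereocenters are untouched.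

**Compound list**

1 | 3-bromo-5-methoxyphenol | COc1cc(O)cc(Br)c1 | starting material
2 | 1-bromo-3-methoxy-5-(prop-2-en-1-yloxy)benzene | COc1cc(OCC=C)cc(Br)c1 | intermediate
3 | 3-bromo-5-methoxy-2-(prop-2-en-1-yl)phenol | COc1cc(O)c(CC=C)c(Br)c1 | intermediate
4 | 1-bromo-5-methoxy-3-(methoxymethoxy)-2-(prop-2-en-1-yl)benzene | COCOc1cc(OC)cc(Br)c1CC=C | intermediate
5 | 1-bromo-6-iodo-5-methoxy-3-(methoxymethoxy)-2-(prop-2-en-1-yl)benzene | COCOc1cc(OC)c(I)c(Br)c1CC=C | intermediate
6 | 1-bromo-5-methoxy-3-(methoxymethoxy)-6-(3-methylbut-2-en-1-yl)-2-(prop-2-en-1-yl)benzene | COCOc1cc(OC)c(CC=C(C)C)c(Br)c1CC=C | intermediate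
7 | (2E)-4-[2-bromo-4-methoxy-6-(methoxymethoxy)-3-(3-methylbut-2-en-1-yl)phenyl]-2-methylbut-2-enal | COCOc1cc(OC)c(CC=C(C)C)c(Br)c1C/C=C(\C)C=O | intermediate
8 | 3,4-dihydroxybenzaldehyde | O=Cc1ccc(O)c(O)c1 | starting material
9 | 3,4-bis[(tert-butyldimethylsilyl)oxy]benzaldehyde | O=Cc1ccc(O[Si](C)(C)C(C)(C)C)c(O[Si](C)(C)C(C)(C)C)c1 | intermediate
10 | 4-ethenyl-1,2-bis[(tert-butyldimethylsilyl)oxy]benzene | C=Cc1ccc(O[Si](C)(C)C(C)(C)C)c(O[Si](C)(C)C(C)(C)C)c1 | intermediate
11 | (2E)-4-[2-{(E)-2-[3,4-bis(tert-butyldimethylsilyloxy)phenyl]ethenyl}-4-methoxy-6-(methoxymethoxy)-3-(3-methylbut-2-en-1-yl)phenyl]-2-methylbut-2-enal | COCOc1cc(OC)c(CC=C(C)C)c(/C=C/c2ccc(O[Si](C)(C)C(C)(C)C)c(O[Si](C)(C)C(C)(C)C)c2)c1C/C=C(\C)C=O | intermediate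
12 | (2E)-4-[2-[(E)-2-(3,4-dihydroxyphenyl)ethenyl]-4-methoxy-6-(methoxymethoxy)-3-(3-methylbut-2-en-1-yl)phenyl]-2-methylbut-2-enal | COCOc1cc(OC)c(CC=C(C)C)c(/C=C/c2ccc(O)c(O)c2)c1C/C=C(\C)C=O | intermediate
13 | (1R,2R,2aR,7aS)-2-(3,4-dihydroxyphenyl)-4-methoxy-6-(methoxymethoxy)-1-methyl-3-(3-methylbut-2-en-1-yl)-2,2a,7,7a-tetrahydro-1H-cyclobuta[a]indene-1-carbaldehyde (cis ring fusion, aryl trans to ring A, formyl cis to aryl) | COc1cc(OCOC)c2c(c1CC=C(C)C)[C@@H]1[C@H](C2)[C@@](C)(C=O)[C@H]1c1ccc(O)c(O)c1 | intermediate
14 | N-(tert-butyldimethylsilyl)hydrazone of 13 (E at C=N) | COc1cc(OCOC)c2c(c1CC=C(C)C)[C@@H]1[C@H](C2)[C@@](C)(/C=N/N[Si](C)(C)C(C)(C)C)[C@H]1c1ccc(O)c(O)c1 | intermediate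
15 | 4-[(2S,2aR,7aS)-4-methoxy-6-(methoxymethoxy)-1,1-dimethyl-3-(3-methylbut-2-en-1-yl)-2,2a,7,7a-tetrahydro-1H-cyclobuta[a]inden-2-yl]benzene-1,2-diol | COc1cc(OCOC)c2c(c1CC=C(C)C)[C@@H]1[C@H](C2)C(C)(C)[C@H]1c1ccc(O)c(O)c1 | intermediate
16 | (2S,2aR,7aS)-2-(3,4-dihydroxyphenyl)-4-methoxy-1,1-dimethyl-3-(3-methylbut-2-en-1-yl)-2,2a,7,7a-tetrahydro-1H-cyclobuta[a]inden-6-ol | COc1cc(O)c2c(c1CC=C(C)C)[C@@H]1[C@H](C2)C(C)(C)[C@H]1c1ccc(O)c(O)c1 | target

**Step count and risks**

Total step count: 13. Longest linear sequence: 11 (steps 1–6 and 9–13, from compound 1).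

Steps most likely to fail:

1. Step 11 (proposed new method). The vinylogous addition may be too slow against the hindered α-branched iminium ion, the quinone methide intermediate may tautomerise to a benzylidene-indane instead of closing the four-membered ring, or facial selectivity may be poor. Fallback with known chemistry, from 11 back to 13: compound 11 would be irradiated with blue light in MeCN with [Ir(dF(CF3)ppy)2(dtbbpy)]PF6 (1 mol %) in a triplet-sensitised intramolecular styrene–alkene [2+2] photocycloaddition. The benzylic radical end of the excited stilbene should add 5-exo to the enal β-carbon in preference to the prenyl group, giving the racemic bis-silyl cyclobutane aldehyde F1. Desilylation as in step 10 would give the racemic catechol aldehyde F2, from which 13 would be separated by preparative HPLC on a chiral stationary phase.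

2. Step 9. Oxidative addition into the doubly ortho-substituted C–Br bond may be sluggish, so that palladium hydride isomerisation of the enal arm or loss of the silyl groups takes over. Fallback, from 10 back to 11: styrene 10 would be converted by cross-metathesis with vinylboronic acid pinacol ester (second-generation Grubbs catalyst, CH2Cl2, 40 °C) into the (E)-alkenylboronic ester F3. F3 would be joined to bromide 7 by Suzuki–Miyaura coupling (Pd(OAc)2, SPhos, K3PO4, THF/H2O, 50 °C) to give 11.

3. Step 12. The donor–acceptor cyclobutane may open by retro-Michael fragmentation before the hydrazone has formed, or the strong base may shift the prenyl double bond into conjugation with ring A. Fallback, from 13 back to 15: aldehyde 13 would be condensed with p-toluenesulfonyl hydrazide (EtOH, rt) to the tosylhydrazone F4. F4 would be reduced with catecholborane (CHCl3, 0 °C) and then heated with NaOAc·3H2O, so that the deoxygenation runs by hydride addition and sulfinate loss without strong base, to give 15.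

**Further compounds**

F1 | step 11 | racemic (1R*,2R*,2aR*,7aS*)-2-{3,4-bis[(tert-butyldimethylsilyl)oxy]phenyl}-4-methoxy-6-(methoxymethoxy)-1-methyl-3-(3-methylbut-2-en-1-yl)-2,2a,7,7a-tetrahydro-1H-cyclobuta[a]indene-1-carbaldehyde (one enantiomer drawn) | COc1cc(OCOC)c2c(c1CC=C(C)C)[C@@H]1[C@H](C2)[C@@](C)(C=O)[C@H]1c1ccc(O[Si](C)(C)C(C)(C)C)c(O[Si](C)(C)C(C)(C)C)c1
F2 | step 11 | racemate of 13 (one enantiomer drawn) | COc1cc(OCOC)c2c(c1CC=C(C)C)[C@@H]1[C@H](C2)[C@@](C)(C=O)[C@H]1c1ccc(O)c(O)c1
F3 | step 9 | 2-[(E)-2-{3,4-bis[(tert-butyldimethylsilyl)oxy]phenyl}ethenyl]-4,4,5,5-tetramethyl-1,3,2-dioxaborolane | CC1(C)OB(/C=C/c2ccc(O[Si](C)(C)C(C)(C)C)c(O[Si](C)(C)C(C)(C)C)c2)OC1(C)C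
F4 | step 12 | N'-(4-methylbenzenesulfonyl)hydrazone of 13 (E at C=N) | COc1cc(OCOC)c2c(c1CC=C(C)C)[C@@H]1[C@H](C2)[C@@](C)(/C=N/NS(=O)(=O)c2ccc(C)cc2)[C@H]1c1ccc(O)c(O)c1
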